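The furan ring is disconnected at C2–C3 of the benzofuran. C2 is attached both to O1 and to the 4-methoxyphenyl ring, and that O1–C2–aryl array is simply a 4-methoxybenzyl ether of the phenol oxygen on ring B. A carbene carbon placed ortho to that ether (the future C3) therefore only has to insert into an OCH2 C–H bond. This one operation closes the five-membered oxygen ring as a 2-aryl-2,3-dihydrobenzofuran, which DDQ then aromatises. The precursor is the (2S)-7-methoxyflavanone whose ring B carries a diazomethyl group beside the 4-methoxybenzyloxy group. Its ring C stereocentre is set earlier by enantioselective conjugate addition of an arylboronic acid to 7-methoxychromone.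

Key step: step 7

Remark on the chemistry: the (R)-configured pyridine–oxazoline ligand is assumed to direct aryl transfer to the chromone face that gives 2S, by analogy with its sense of induction on cyclic enones; if the first run showed the opposite sense, the mirror-image ligand would be used with no other change.

Step 1
Reactants: 1 5-bromosalicylaldehyde (5-bromo-2-hydroxybenzaldehyde); 2 4-methoxybenzyl chloride
Product: 3 5-bromo-2-[(4-methoxyphenyl)methoxy]benzaldehyde
Conditions: K2CO3, DMF, 60 °C
Reagents that add atoms: none
Why: Williamson ether synthesis, in which the acidic ortho-formyl phenol is deprotonated by K2CO3 and the phenoxide displaces chloride from the reactive benzylic halide while the aldehyde is inert to the mild base.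

Step 2
Reactants: 3 5-bromo-2-[(4-methoxyphenyl)methoxy]benzaldehyde
Product: 4 2-[(4-methoxyphenyl)methoxy]-5-(4,4,5,5-tetramethyl-1,3,2-dioxaborolan-2-yl)benzaldehyde
Conditions: B2pin2, PdCl2(dppf) (3 mol %), KOAc, 1,4-dioxane, 85 °C
Reagents that add atoms: bis(pinacolato)diboron, CC1(C)OB(OC1(C)C)B1OC(C)(C)C(C)(C)O1
Why: Miyaura borylation, in which zerovalent palladium inserts into the aryl bromide, acetate-assisted transmetalation with the diboron and reductive elimination give the aryl pinacol boronate, and KOAc is too weak a base to disturb the aldehyde or the ether.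

Step 3
Reactants: 4 2-[(4-methoxyphenyl)methoxy]-5-(4,4,5,5-tetramethyl-1,3,2-dioxaborolan-2-yl)benzaldehyde
Product: 5 [3-formyl-4-[(4-methoxyphenyl)methoxy]phenyl]boronic acid
Conditions: NaIO4, NH4OAc, acetone/H2O, 25 °C
Reagents that add atoms: water, O
Why: Oxidative deprotection of a pinacol boronate, in which periodate cleaves the pinacol freed by reversible hydrolysis and so drives the equilibrium to the free boronic acid, which transmetalates to divalent palladium under base-free conditions far better than the ester, while aldehyde and benzylic ether are inert to periodate.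

Step 4
Reactants: 5 [3-formyl-4-[(4-methoxyphenyl)methoxy]phenyl]boronic acid; 6 7-methoxychromone
Product: 7 (2S)-2-[3-formyl-4-[(4-methoxyphenyl)methoxy]phenyl]-7-methoxychroman-4-one
Conditions: Pd(OCOCF3)2 (5 mol %), (R)-t-BuPyOx (6 mol %), NH4PF6 (30 mol %), H2O (5 equiv), ClCH2CH2Cl, 60 °C
Reagents that add atoms: none
Why: Enantioselective conjugate addition of an arylboronic acid to a chromone under cationic divalent palladium/pyridine–oxazoline catalysis, a known route to flavanones, in which transmetalation, carbopalladation of the chromone C2=C3 bond on the face left open by the tert-butyl group of the (R)-ligand (setting C2 as S) and protonolysis of the palladium enolate occur in a base-free medium that should neither open ring C nor let the aryl–palladium species add to the formyl group.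

Step 5
Reactants: 7 (2S)-2-[3-formyl-4-[(4-methoxyphenyl)methoxy]phenyl]-7-methoxychroman-4-one
Product: 8 (2S)-2-[3-[(E)-hydrazinylidenemethyl]-4-[(4-methoxyphenyl)methoxy]phenyl]-7-methoxychroman-4-one
Conditions: N2H4·H2O (5 equiv), EtOH/THF, 0 °C, 30 min; cold aqueous work-up, crude used at once
Reagents that add atoms: hydrazine hydrate, NN.O
Why: Hydrazone condensation that should be aldehyde-selective, because the aryl aldehyde reacts within minutes in the cold whereas the C4 ketone is deactivated by the 7-methoxy group and the ring oxygen and normally needs acid and heat; excess hydrazine suppresses azine formation, and the short cold exposure should leave the base-sensitive C2 untouched.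

Step 6
Reactants: 8 (2S)-2-[3-[(E)-hydrazinylidenemethyl]-4-[(4-methoxyphenyl)methoxy]phenyl]-7-methoxychroman-4-one
Product: 9 (2S)-2-[3-(diazomethyl)-4-[(4-methoxyphenyl)methoxy]phenyl]-7-methoxychroman-4-one, kept as a cold filtered solution
Conditions: activated MnO2 (6 equiv), Na2SO4, CH2Cl2, 0 °C, dark; filtered through Celite, solution used at once
Reagents that add atoms: none
Why: Dehydrogenation of an N-unsubstituted aryl hydrazone to the aryl diazomethane by MnO2, a known neutral heterogeneous oxidation that should leave the ketone, the ethers and the ring C stereocentre alone, with the unstabilised diazo compound never concentrated.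

Step 7
Reactants: 9 (2S)-2-[3-(diazomethyl)-4-[(4-methoxyphenyl)methoxy]phenyl]-7-methoxychroman-4-one
Product: 10 (2S)-7-methoxy-2-[2-(4-methoxyphenyl)-2,3-dihydro-1-benzofuran-5-yl]chroman-4-one, both epimers at dihydrofuran C2
Conditions: Rh2(OAc)4 (2 mol %), CH2Cl2, 25 °C, cold solution of 9 added over 3 h by syringe pump
Reagents that add atoms: none
Why: Rh2(OAc)4 takes N2 from the aryl diazomethane to give a donor-type rhodium carbene, whose carbon (the future furan C3) inserts through a concerted three-centre, hydride-transfer-like transition state into one C–H bond of the neighbouring OCH2Ar group and so forms the C2–C3 bond. The closest known reaction type is the dirhodium- or ruthenium-porphyrin-catalysed intramolecular C–H insertion of ortho-alkoxyaryl diazomethanes to 2,3-dihydrobenzofurans. The one ring closes by 1,5 C–H insertion through a five-membered cyclic arrangement of carbene carbon, two aromatic carbons, ether oxygen and the benzylic carbon. The new stereocentre at dihydrofuran C2 is left uncontrolled, since neither the achiral catalyst nor the remote C2 of ring C biases it, and this does no harm because step 8 turns that carbon into an sp2 centre. The step needs insertion to outrun carbene dimerisation, azine formation and attack at other sites; the ortho placement makes the ether CH2, activated by both the oxygen and the anisyl ring, the only C–H bond within five-membered reach, and slow addition at high dilution keeps the diazo concentration low. The medium is neutral, so the flavanone stereocentre should keep its configuration.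

Step 8
Reactants: 10 (2S)-7-methoxy-2-[2-(4-methoxyphenyl)-2,3-dihydro-1-benzofuran-5-yl]chroman-4-one
Product: 11 (2S)-7-methoxy-2-[2-(4-methoxyphenyl)-1-benzofuran-5-yl]chroman-4-one
Conditions: DDQ (1.2 equiv), anhydrous 1,4-dioxane, 80 °C
Reagents that add atoms: none
Why: DDQ dehydrogenation, in which hydride is taken from dihydrofuran C2 (the cation being stabilised by the ring oxygen and the 4-methoxyphenyl group) and loss of the C3 proton aromatises both epimers to the same benzofuran, while the C2–H of ring C, next to a carbonyl-conjugated oxygen and β to the ketone, should lose hydride far more slowly when DDQ is limited.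

Compound list
1 | 5-bromosalicylaldehyde (5-bromo-2-hydroxybenzaldehyde) | O=Cc1cc(Br)ccc1O | starting material
2 | 4-methoxybenzyl chloride | COc1ccc(CCl)cc1 | starting material
3 | 5-bromo-2-[(4-methoxyphenyl)methoxy]benzaldehyde | COc1ccc(COc2ccc(Br)cc2C=O)cc1 | intermediate
4 | 2-[(4-methoxyphenyl)methoxy]-5-(4,4,5,5-tetramethyl-1,3,2-dioxaborolan-2-yl)benzaldehyde | COc1ccc(COc2ccc(B3OC(C)(C)C(C)(C)O3)cc2C=O)cc1 | intermediate
5 | [3-formyl-4-[(4-methoxyphenyl)methoxy]phenyl]boronic acid | COc1ccc(COc2ccc(B(O)O)cc2C=O)cc1 | intermediate
6 | 7-methoxychromone (7-methoxy-4H-chromen-4-one) | COc1ccc2c(=O)ccoc2c1 | starting material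
7 | (2S)-2-[3-formyl-4-[(4-methoxyphenyl)methoxy]phenyl]-7-methoxychroman-4-one | COc1ccc(COc2ccc([C@@H]3CC(=O)c4ccc(OC)cc4O3)cc2C=O)cc1 | intermediate
8 | (2S)-2-[3-[(E)-hydrazinylidenemethyl]-4-[(4-methoxyphenyl)methoxy]phenyl]-7-methoxychroman-4-one | COc1ccc(COc2ccc([C@@H]3CC(=O)c4ccc(OC)cc4O3)cc2/C=N/N)cc1 | intermediate
9 | (2S)-2-[3-(diazomethyl)-4-[(4-methoxyphenyl)methoxy]phenyl]-7-methoxychroman-4-one | COc1ccc(COc2ccc([C@@H]3CC(=O)c4ccc(OC)cc4O3)cc2C=[N+]=[N-])cc1 | intermediate
10 | (2S)-7-methoxy-2-[2-(4-methoxyphenyl)-2,3-dihydro-1-benzofuran-5-yl]chroman-4-one, both epimers at dihydrofuran C2 | COc1ccc(C2Cc3cc([C@@H]4CC(=O)c5ccc(OC)cc5O4)ccc3O2)cc1 | intermediate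
11 | (2S)-7-methoxy-2-[2-(4-methoxyphenyl)-1-benzofuran-5-yl]chroman-4-one | COc1ccc(-c2cc3cc([C@@H]4CC(=O)c5ccc(OC)cc5O4)ccc3o2)cc1 | target

Total step count: 8
Longest linear sequence: 8 steps (1 → 3 → 4 → 5 → 7 → 8 → 9 → 10 → 11); 6 enters at step 4.

Steps most likely to fail, riskiest first

First, step 7. Bimolecular decay of the carbene (coupling with a second diazo molecule to a stilbene or an azine) may outrun the intramolecular insertion. The fallback gives up the late furan closure and builds the benzofuran before ring C by known alkyne chemistry. 4-Bromo-2-iodophenol and 4-ethynylanisole, both catalogue compounds, would be coupled and cyclised in one pot under Sonogashira conditions (PdCl2(PPh3)2, CuI, Et3N, DMF, 60 °C) to 5-bromo-2-(4-methoxyphenyl)-1-benzofuran F1. Miyaura borylation as in step 2 would give 2-[2-(4-methoxyphenyl)-1-benzofuran-5-yl]-4,4,5,5-tetramethyl-1,3,2-dioxaborolane F2. Periodate cleavage as in step 3 would give [2-(4-methoxyphenyl)-1-benzofuran-5-yl]boronic acid F3. This would be added to the chromone under the conditions of step 4. The fallback sets out from compound 6 and comes back to the route at the target 11.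

Second, step 6. The unstabilised, electron-rich diazo compound may be lost while it is generated and handled, by acid-induced loss of N2 on the oxide surface or by azine formation with unreacted hydrazone. The fallback releases the same diazo compound slowly in the presence of the catalyst by a Bamford–Stevens fragmentation, which also removes the exposure to free hydrazine in step 5. Aldehyde 7 would be condensed with tosylhydrazide (MeOH, 25 °C) to (2S)-7-methoxy-2-[4-[(4-methoxyphenyl)methoxy]-3-[(E)-(tosylhydrazinylidene)methyl]phenyl]chroman-4-one F4. One equivalent of LiN(SiMe3)2 (THF, −78 °C) would be consumed entirely by the acidic sulfonamide N–H to give the lithium salt of that tosylhydrazone F5. Warming F5 to 40 °C in 1,4-dioxane with benzyltriethylammonium chloride and Rh2(OAc)4 should release 9 gradually and convert it as it forms. The fallback sets out from compound 7 and comes back to the route at compound 10.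

Third, step 4. Carbopalladation of the electron-rich chromone may be slow enough for protodeboronation of the boronic acid to take over, or facial selectivity may be poor. The fallback switches to a rhodium-catalysed Hayashi–Miyaura addition with the aldehyde masked, because aryl–rhodium species add to free aldehydes. Boronic acid 5 would be treated with HC(OMe)3 and catalytic pyridinium p-toluenesulfonate in MeOH, then worked up with aqueous NaHCO3, to give [3-(dimethoxymethyl)-4-[(4-methoxyphenyl)methoxy]phenyl]boronic acid F6. Addition of F6 to 6 with [Rh(OH)(cod)]2 and an electron-poor atropisomeric bisphosphine (antipode chosen to give 2S) in toluene at 25–40 °C would give (2S)-2-[3-(dimethoxymethyl)-4-[(4-methoxyphenyl)methoxy]phenyl]-7-methoxychroman-4-one F7. Pyridinium p-toluenesulfonate in wet acetone would then release the aldehyde. The fallback sets out from compound 5 and comes back to the route at compound 7.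

Further compounds
F1 | step 7 | 5-bromo-2-(4-methoxyphenyl)-1-benzofuran | COc1ccc(-c2cc3cc(Br)ccc3o2)cc1
F2 | step 7 | 2-[2-(4-methoxyphenyl)-1-benzofuran-5-yl]-4,4,5,5-tetramethyl-1,3,2-dioxaborolane | COc1ccc(-c2cc3cc(B4OC(C)(C)C(C)(C)O4)ccc3o2)cc1
F3 | step 7 | [2-(4-methoxyphenyl)-1-benzofuran-5-yl]boronic acid | COc1ccc(-c2cc3cc(B(O)O)ccc3o2)cc1
F4 | step 6 | (2S)-7-methoxy-2-[4-[(4-methoxyphenyl)methoxy]-3-[(E)-(tosylhydrazinylidene)methyl]phenyl]chroman-4-one | COc1ccc(COc2ccc([C@@H]3CC(=O)c4ccc(OC)cc4O3)cc2/C=N/NS(=O)(=O)c5ccc(C)cc5)cc1
F5 | step 6 | lithium salt of tosylhydrazone F4 | COc1ccc(COc2ccc([C@@H]3CC(=O)c4ccc(OC)cc4O3)cc2/C=N/[N-]S(=O)(=O)c5ccc(C)cc5)cc1.[Li+]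
F6 | step 4 | [3-(dimethoxymethyl)-4-[(4-methoxyphenyl)methoxy]phenyl]boronic acid | COc1ccc(COc2ccc(B(O)O)cc2C(OC)OC)cc1
F7 | step 4 | (2S)-2-[3-(dimethoxymethyl)-4-[(4-methoxyphenyl)methoxy]phenyl]-7-methoxychroman-4-one | COc1ccc(COc2ccc([C@@H]3CC(=O)c4ccc(OC)cc4O3)cc2C(OC)OC)cc1
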